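Remark: ring atoms are numbered as in germacranes (C1–C10 ring; C11, C12, C13 the lactone carbons with C12 the carbonyl; C14 on C10; C15 on C4). The SMILES is read as 1S,4R,5S,6S,7R,8S: a cis-4,5-epoxide, a trans-fused 8,12-lactone and a (Z)-2-methylbut-2-enoate (angelate) on O6.

## Structural features

The target is a germacranolide: a ten-membered carbocycle (C1–C10) with an exocyclic methylene C14 on C10 and a methyl C15 on C4, trans-fused across C7–C8 to an α-methylene-γ-butyrolactone (C11, C12, C13, ring oxygen on C8). C4–C5 is a cis-trisubstituted epoxide and the neighbouring C6 carries an angelate, so C4, C5, C6, C7 and C8 form an unbroken row of five stereocentres. The sixth stereocentre, the C1 carbinol, stands alone between the sp2 carbon C10 and the methylene C2, two CH2 groups away from C4. The fragile groups are the angelate (Z to E isomerisation to the tiglate with nucleophiles or base), the 2,3-epoxy alcohol unit C4–C6 (epoxide migration, acid opening), the α-methylene lactone (Michael acceptor) and the allylic alcohol at C1. The real difficulty is the ten-membered ring together with the remote C1 centre, which any ring closure by carbonyl addition at C1 would leave to the conformation of the forming medium ring. The key step exploits that C1 is a single carbon between an alkenyl carbon (C10, already bearing C14) and an alkyl carbon (C2): as a ketone this is the product of a carbonylative cross-coupling, so carbon monoxide can supply C1 while the ring closes, and a catalyst can set the C1 configuration afterwards.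

## Logic of the disconnections

19 to 18. The C1–H bond is removed, taking the isolated carbinol back to a ketone. The ring-closing event then creates no stereocentre, and C1 becomes a carbon that can be introduced as a one-carbon unit. The forward step must be a 1,2-reduction of a 2-methylene ketone with catalyst control of the face, sparing the lactone methylene, the angelate and the epoxide.

18 to 16 (through 17). Two ring bonds are cut, C10–C1 and C1–C2, and C1 leaves as carbon monoxide. C10 becomes an alkenyl iodide and C2 the end of a vinyl group (C2=C3) on C4, which is hydroborated to 17 in the forward sense. This is the one place where the ring can be closed without forming a stereocentre and with two simple termini. The gain is an open chain in which all five remaining stereocentres can be assembled from two fragments. The forward step needs chemoselective hydroboration, CO insertion before transmetalation, and ring closure in preference to oligomerisation.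

16 to 13 and 14. The ester C–O bond at O6 is cut. The isomerisation-prone acyl group is attached once, to a free hydroxyl, before palladium is used and after all C–C bonds of the open chain exist. The forward acylation must keep the Z geometry and must not use strong base next to the epoxy alcohol.

13 to 4 and 12. The C6–C7 bond is cut. A β-(1-hydroxyalkyl)-α-methylene-γ-lactone is the product of γ-allylation of an aldehyde by a 3-(halomethyl)butenolide. The molecule falls into a C2–C6 fragment (with C15) and a C7–C14 fragment. The forward step must set C6 and C7 at once, with the face of the aldehyde, the closed transition state and the C8 substituent all pointing the same way, and the metal must insert only into the allylic C–Br bond.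

12 to 11, then 9 and 10. The C7=C11 bond (ring-closing metathesis) and then the O8–C12 ester bond are cut. The butenolide is built with its bromomethyl group in place from an allylic alcohol and a commercial acid. The metathesis must leave the iodoalkene alone.

9 to 8, 7, then 5 and 6. The C–I bond goes back to C–Br, the single enantiomer to the racemate, and the C8–C9 bond is cut into two three-carbon pieces. The iodide is required by the carbonylative coupling. The forward steps need 1,2-addition to the enal and an efficient resolution.

4 to 3, 2 and 1. The aldehyde goes back to the alcohol, the epoxide to the Z-allylic alcohol (C4 and C5 set together by reagent control), and the vinyl group to the ethynyl group of a commercial Z-enynol. The forward steps need a semihydrogenation that stops at the diene and an epoxidation that touches only the allylic double bond.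

## Other disconnections considered

Alternative 1: the cut that comes to mind first is C6–C7 (or C7–C8) inside the ring, with an intramolecular Barbier or Nozaki–Hiyama–Kishi allylation of the open-chain bromide aldehyde A1 closing the ring at the lactone. In A1 the aldehyde is tethered to C8, so the tether, not the C8 substituent, decides which face of C7 reacts, and cis or trans ring fusion cannot be argued from a simple rule. C6 and C7 would both be set under medium-ring control in the ring-closing event, and A1 needs C1 in place and protected, which makes the linear sequence longer. The chosen plan forms the same C6–C7 bond between two fragments, where attack anti to the C8 substituent is reliable.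

Alternative 2: a ring expansion that cuts C8–C9 and re-forms C1–C6, the forward step being an anionic oxy-Cope rearrangement of the dienol A3, made from the monoterpene enone A2 and a 2-oxygenated vinyl anion that carries C7, C8, C11 and C12. A2 already holds C1–C6, C10, C14, C15, the cis C4=C5 bond and the C6 oxygen, and a chair transition state would relay its stereocentre to C8. The difficulty is C7: it would be set by protonation of the ring-expanded enolate on the face anti to the new C8–C9 bond, which gives the cis ring fusion, not the trans fusion of the target. The epoxide (on a Z-enone) and the C1 oxygen (ene oxidation of the 1(10)-alkene) would then both have to be introduced under conformational control of the ten-membered ring. The chosen plan sets every centre by a local or catalyst-controlled event.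

Alternative 3: a cut at C2–C3, the forward step being ring-closing metathesis to the triene A4 followed by saturation of the new C2=C3 bond. The new 1,2-disubstituted alkene would have to be reduced in the presence of two 1,1-disubstituted alkenes (one conjugated), the angelate and a vinyl epoxide, and no reagent offers that selectivity. The chosen plan uses the same vinyl group on C4 but turns it into sp3 carbon in the bond-forming step itself.

Key step: step 11

## Route

Step 1
Reactants: 1 (2Z)-3-methylpent-2-en-4-yn-1-ol
Product: 2 (2Z)-3-methylpenta-2,4-dien-1-ol
Conditions: H2 (1 atm), Pd/CaCO3–Pb(OAc)2 (Lindlar catalyst), quinoline, EtOAc, rt, stopped after 1 equiv H2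
Reagents that add atoms: none
Why: Lindlar semihydrogenation should take the terminal alkyne to the vinyl group and stop there on the poisoned catalyst; the Z-trisubstituted alkene is not touched and no stereocentre is involved.

Step 2
Reactants: 2 (2Z)-3-methylpenta-2,4-dien-1-ol
Product: 3 [(2S,3R)-3-ethenyl-3-methyloxiran-2-yl]methanol
Conditions: Ti(OiPr)4 (10 mol%), L-(+)-diethyl tartrate (12 mol%), t-BuOOH, 4 Å MS, CH2Cl2, −20 °C
Reagents that add atoms: tert-butyl hydroperoxide CC(C)(C)OO
Why: Sharpless asymmetric epoxidation: the titanium tartrate binds the allylic hydroxyl, so only the allylic double bond (future C4–C5) is oxidised; the cis epoxide follows from the Z-alkene, and L-(+)-tartrate should deliver oxygen to the face that gives C4 R and C5 S, as for other Z-3,3-disubstituted allylic alcohols.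

Step 3
Reactants: 3 [(2S,3R)-3-ethenyl-3-methyloxiran-2-yl]methanol
Product: 4 (2R,3R)-3-ethenyl-3-methyloxirane-2-carbaldehyde
Conditions: Dess–Martin periodinane, pyridine, CH2Cl2, 0 °C; solution used directly
Reagents that add atoms: none
Why: Dess–Martin oxidation under buffered, non-basic conditions should give the epoxy aldehyde without epimerising C5 or opening the vinyl epoxide (the descriptor at C5 changes by priority only).

Step 4
Reactants: 5 prop-2-enal; 6 2,3-dibromoprop-1-ene
Product: 7 rac-5-bromohexa-1,5-dien-3-ol
Conditions: In powder, THF/H2O (1:1), 0 °C to rt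
Reagents that add atoms: none
Why: Indium-mediated Barbier allylation: indium inserts into the allylic C–Br bond only, and the allylindium adds 1,2 to the enal, forming the C8–C9 bond and the racemic C8 carbinol with the 2-bromoalkene intact.

Step 5
Reactants: 7 rac-5-bromohexa-1,5-dien-3-ol
Product: 8 (3S)-5-bromohexa-1,5-dien-3-ol
Conditions: Ti(OiPr)4, D-(−)-diisopropyl tartrate, t-BuOOH (0.6 equiv), 4 Å MS, CH2Cl2, −20 °C; unreacted alcohol recovered
Reagents that add atoms: none
Why: Sharpless kinetic resolution: with D-(−)-tartrate the (R)-vinyl carbinol should be epoxidised much faster, leaving the (S)-alcohol, which fixes C8; the 2-bromoalkene is not allylic and stays.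

Step 6
Reactants: 8 (3S)-5-bromohexa-1,5-dien-3-ol
Product: 9 (3S)-5-iodohexa-1,5-dien-3-ol
Conditions: NaI, CuI (5 mol%), trans-N,N′-dimethylcyclohexane-1,2-diamine (10 mol%), 1,4-dioxane, 110 °C
Reagents that add atoms: sodium iodide [Na+].[I-]
Why: Copper-catalysed halogen exchange of the alkenyl bromide (Finkelstein type), driven by precipitation of NaBr; the iodide is wanted because it inserts palladium and CO under the mild conditions of step 11, and the stereocentre is not involved.

Step 7
Reactants: 9 (3S)-5-iodohexa-1,5-dien-3-ol; 10 2-(bromomethyl)prop-2-enoic acid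
Product: 11 (3S)-5-iodohexa-1,5-dien-3-yl 2-(bromomethyl)prop-2-enoate
Conditions: DCC, DMAP (5 mol%), CH2Cl2, −10 to 0 °C
Reagents that add atoms: none
Why: Steglich esterification acylates O8 with retention at C8; the low temperature and low DMAP loading should keep the allylic bromide from being displaced.

Step 8
Reactants: 11 (3S)-5-iodohexa-1,5-dien-3-yl 2-(bromomethyl)prop-2-enoate
Product: 12 (5S)-3-(bromomethyl)-5-(2-iodoprop-2-en-1-yl)furan-2(5H)-one
Conditions: second-generation Grubbs catalyst RuCl2(=CHPh)(PCy3)(H2IMes) (5 mol%), CH2Cl2, 40 °C, 5 mM
Reagents that add atoms: none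
Why: Ring-closing metathesis between the vinyl group and the acrylate double bond closes the five-membered butenolide (C7=C11) with loss of ethene; the 1,1-disubstituted iodoalkene is a poor partner for the ruthenium carbene and should remain, and C8 is untouched.

Step 9
Reactants: 4 (2R,3R)-3-ethenyl-3-methyloxirane-2-carbaldehyde; 12 (5S)-3-(bromomethyl)-5-(2-iodoprop-2-en-1-yl)furan-2(5H)-one
Product: 13 (4S,5S)-4-{(S)-[(2S,3R)-3-ethenyl-3-methyloxiran-2-yl](hydroxy)methyl}-5-(2-iodoprop-2-en-1-yl)-3-methylideneoxolan-2-one
Conditions: In powder, THF/H2O (4:1), 0 °C to rt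
Reagents that add atoms: none
Why: Indium Barbier γ-allylation: the allylindium from 12 should bond through C7 in a six-membered chair (Zimmerman–Traxler) transition state, which sets the C6/C7 relation, while Felkin–Anh attack anti to the epoxide C–O bond sets C5/C6 and approach anti to the C8 side chain sets the trans C7/C8 relation; with (S)-12 and (2R,3R)-4 all three preferences agree. The double bond moves to C11=C13 and unveils the α-methylene lactone with O6 free (the C7 descriptor reads S here only because O6 is not yet acylated).

Step 10
Reactants: 13 (4S,5S)-4-{(S)-[(2S,3R)-3-ethenyl-3-methyloxiran-2-yl](hydroxy)methyl}-5-(2-iodoprop-2-en-1-yl)-3-methylideneoxolan-2-one; 14 (2Z)-2-methylbut-2-enoic acid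
Product: 16 (S)-[(2S,3R)-3-ethenyl-3-methyloxiran-2-yl][(2S,3R)-2-(2-iodoprop-2-en-1-yl)-4-methylidene-5-oxooxolan-3-yl]methyl (2Z)-2-methylbut-2-enoate, via mixed anhydride 15 (not isolated)
Conditions: 14, 2,4,6-trichlorobenzoyl chloride, Et3N, toluene, rt; then 13, toluene, 75 °C (no DMAP)
Reagents that add atoms: none
Why: Yamaguchi-type mixed-anhydride acylation without a nucleophilic catalyst should acylate O6 with retention at C6 and keep the Z geometry of the angelate; no strong base is present that could move the epoxide.

Step 11
Reactants: 16 (S)-[(2S,3R)-3-ethenyl-3-methyloxiran-2-yl][(2S,3R)-2-(2-iodoprop-2-en-1-yl)-4-methylidene-5-oxooxolan-3-yl]methyl (2Z)-2-methylbut-2-enoate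
Product: 18 (4R,5S,6S,7R,8S)-4,5-epoxy-6-[(2Z)-2-methylbut-2-enoyloxy]-1-oxogermacra-10(14),11(13)-dien-8,12-olide, via B-alkyl-9-BBN adduct 17 (not isolated)
Conditions: 9-BBN-H (1.3 equiv), THF, 0 °C to rt; then slow addition to Pd(PPh3)4 (10 mol%), K3PO4, CO (1 atm), 1,4-dioxane, 40–50 °C, final 2 mM
Reagents that add atoms: carbon monoxide [C-]#[O+]
Why: 9-BBN should add only to the monosubstituted C2=C3 vinyl group (the other alkenes are 1,1-disubstituted or trisubstituted and two are conjugated), placing boron on C2 to give 17. Zerovalent palladium then inserts into the C10–I bond, CO inserts to give the C1 acylpalladium, phosphate-activated B-alkyl transmetalation brings in C2, and reductive elimination forms C1–C2. The closest known reaction type is the carbonylative Suzuki–Miyaura coupling of iodoalkenes with B-alkyl-9-BBN reagents, known also in ring-forming intramolecular form for 2-methylenecycloalkanones, together with carbonylative cross-coupling macrocyclisations of the Stille type. One ring is closed, the ten-membered carbocycle, by a (9+1) carbonylative annulation that makes C10–C1 and C1–C2, the closing event being reductive elimination from an eleven-membered acyl(alkyl)palladacycle. No stereocentre is formed, because C1 arrives as a carbonyl carbon, and the five existing centres are remote from both reacting ends. The step needs CO insertion before transmetalation, which the alkenyl iodide and 1 atm CO favour, the more so as direct coupling would have to close a more strained nine-membered ring. It also needs ring closure in preference to intermolecular coupling, which slow addition of 17 to the catalyst (high dilution) secures. The α-methylene lactone cannot intercept the alkenyl- or acylpalladium within the molecule without forming a bridged bicycle, and once the vinyl epoxide has been hydroborated neither the epoxide nor the angelate reacts with zerovalent palladium.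

Step 12
Reactants: 18 (4R,5S,6S,7R,8S)-4,5-epoxy-6-[(2Z)-2-methylbut-2-enoyloxy]-1-oxogermacra-10(14),11(13)-dien-8,12-olide
Product: 19 (1S,4R,5S,6S,7R,8S)-4,5-epoxy-1-hydroxy-6-[(2Z)-2-methylbut-2-enoyloxy]germacra-10(14),11(13)-dien-8,12-olide
Conditions: (R)-Me-CBS oxazaborolidine (20 mol%), catecholborane, toluene/CH2Cl2, −78 °C
Reagents that add atoms: none
Why: Corey–Bakshi–Shibata reduction: the ketone binds with the alkenyl carbon C10 as the large and the C2 methylene as the small substituent, so the (R)-catalyst should deliver hydride to the face that gives the (1S)-carbinol; the reduction is 1,2-selective and should leave the lactone methylene, the angelate and the epoxide untouched.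

## Compound list

1 | (2Z)-3-methylpent-2-en-4-yn-1-ol | OC/C=C(/C)C#C | starting material
2 | (2Z)-3-methylpenta-2,4-dien-1-ol | OC/C=C(/C)C=C | intermediate
3 | [(2S,3R)-3-ethenyl-3-methyloxiran-2-yl]methanol | C=C[C@@]1(C)O[C@H]1CO | intermediate
4 | (2R,3R)-3-ethenyl-3-methyloxirane-2-carbaldehyde | C=C[C@@]1(C)O[C@H]1C=O | intermediate
5 | prop-2-enal | C=CC=O | starting material
6 | 2,3-dibromoprop-1-ene | C=C(Br)CBr | starting material
7 | rac-5-bromohexa-1,5-dien-3-ol | C=CC(O)CC(Br)=C | intermediate
8 | (3S)-5-bromohexa-1,5-dien-3-ol | O[C@H](C=C)CC(Br)=C | intermediate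
9 | (3S)-5-iodohexa-1,5-dien-3-ol | O[C@H](C=C)CC(I)=C | intermediate
10 | 2-(bromomethyl)prop-2-enoic acid | C=C(CBr)C(=O)O | starting material
11 | (3S)-5-iodohexa-1,5-dien-3-yl 2-(bromomethyl)prop-2-enoate | C=C(CBr)C(=O)O[C@H](C=C)CC(I)=C | intermediate
12 | (5S)-3-(bromomethyl)-5-(2-iodoprop-2-en-1-yl)furan-2(5H)-one | BrCC1=C[C@H](CC(I)=C)OC1=O | intermediate
13 | (4S,5S)-4-{(S)-[(2S,3R)-3-ethenyl-3-methyloxiran-2-yl](hydroxy)methyl}-5-(2-iodoprop-2-en-1-yl)-3-methylideneoxolan-2-one | C=C1C(=O)O[C@@H](CC(I)=C)[C@@H]1[C@H](O)[C@@H]2O[C@]2(C)C=C | intermediate
14 | (2Z)-2-methylbut-2-enoic acid (angelic acid) | C/C=C(/C)C(=O)O | starting material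
15 | (2Z)-2-methylbut-2-enoic 2,4,6-trichlorobenzoic anhydride | C/C=C(/C)C(=O)OC(=O)c1c(Cl)cc(Cl)cc1Cl | intermediate
16 | (S)-[(2S,3R)-3-ethenyl-3-methyloxiran-2-yl][(2S,3R)-2-(2-iodoprop-2-en-1-yl)-4-methylidene-5-oxooxolan-3-yl]methyl (2Z)-2-methylbut-2-enoate | C=C1C(=O)O[C@@H](CC(I)=C)[C@@H]1[C@H](OC(=O)/C(C)=C\C)[C@@H]2O[C@]2(C)C=C | intermediate
17 | 9-BBN adduct of 16: the ethenyl group on the oxirane converted into CH2CH2–B(9-borabicyclo[3.3.1]nonan-9-yl), boron on C2, all stereocentres as in 16 | C=C1C(=O)O[C@@H](CC(I)=C)[C@@H]1[C@H](OC(=O)/C(C)=C\C)[C@@H]2O[C@]2(C)CCB3C4CCCC3CCC4 | intermediate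
18 | (4R,5S,6S,7R,8S)-4,5-epoxy-6-[(2Z)-2-methylbut-2-enoyloxy]-1-oxogermacra-10(14),11(13)-dien-8,12-olide | C=C1C(=O)O[C@H]2CC(=C)C(=O)CC[C@@]3(C)O[C@H]3[C@@H](OC(=O)/C(C)=C\C)[C@H]12 | intermediate
19 | (1S,4R,5S,6S,7R,8S)-4,5-epoxy-1-hydroxy-6-[(2Z)-2-methylbut-2-enoyloxy]germacra-10(14),11(13)-dien-8,12-olide | C=C1C(=O)O[C@H]2CC(=C)[C@@H](O)CC[C@@]3(C)O[C@H]3[C@@H](OC(=O)/C(C)=C\C)[C@H]12 | target

## Step count and least certain steps

Total: 12 steps. Longest linear sequence: 9 steps (4, 5, 6, 7, 8, 9, 10, 11, 12); steps 1–3 make the second fragment.

Step 11 (key step). The most likely failure is that ring closure is slower than interception of the acylpalladium: by adventitious water (hydroxycarbonylation to an acid), by a second molecule (oligomers), or by premature transmetalation before CO insertion. This is because transmetalation across a forming medium ring is slow. A further risk is base- or palladium hydride-induced migration of the C10=C14 double bond into conjugation within the ring. Fallback: from 16, rhodium-catalysed linear hydroformylation of the vinyl group (Rh(acac)(CO)2, a wide-bite-angle bisphosphite, CO/H2) would give the C1 aldehyde F1. A Nozaki–Hiyama–Kishi ring closure of F1 (CrCl2, catalytic NiCl2, DMF, high dilution) forms C10–C1 by carbonyl addition and should give 19 together with its (1R)-carbinol F2. Dess–Martin oxidation of the mixture converges on 18, where the route is rejoined before step 12.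

Step 9. Poor facial selectivity at the aldehyde (reaction through a transition state with the epoxide substituent axial) would give the C6 epimer, and indium salts in water may open the acid-sensitive vinyl epoxide. Fallback: from 13 (as a mixture at C6), Dess–Martin oxidation gives the epoxy ketone F3, and reduction with Zn(BH4)2 at low temperature, directed by chelation between the ketone and the epoxide oxygen, should set C6 anti to the epoxide. The centre is then made by a reduction, not by the C–C bond formation, and the route is rejoined at 13.

Step 10. The hindered C6 hydroxyl may acylate slowly, and at the temperature needed the angelate can isomerise to the tiglate, or the free hydroxyl can attack C12 and move the lactone from O8 to O6. Fallback: from 13, carbodiimide coupling at 0 °C with 2-[bis(2,2,2-trifluoroethoxy)phosphoryl]propanoic acid gives the phosphonopropionate F4. A Still–Gennari olefination of F4 with acetaldehyde (KN(SiMe3)2, 18-crown-6, THF, −78 °C) then builds the Z-configured 2-methylbut-2-enoate in place and returns to 16.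

Step 12. Insufficient facial selectivity is possible, because the ring may not present the ketone as the simple large/small model assumes; 1,4-reduction of the 2-methylene ketone may also compete. Fallback: from 18, Luche reduction (NaBH4, CeCl3·7H2O, MeOH, −78 °C) gives 19 and the (1R)-carbinol F2. After separation, F2 is inverted by Mitsunobu esterification with chloroacetic acid (PPh3, diisopropyl azodicarboxylate) to the (1S)-chloroacetate F5, and the chloroacetate is removed selectively with thiourea and NaHCO3 in ethanol, arriving at 19.

## Further compounds

F1 | step 11 | (S)-[(2S,3R)-3-methyl-3-(3-oxopropyl)oxiran-2-yl][(2S,3R)-2-(2-iodoprop-2-en-1-yl)-4-methylidene-5-oxooxolan-3-yl]methyl (2Z)-2-methylbut-2-enoate | C=C1C(=O)O[C@@H](CC(I)=C)[C@@H]1[C@H](OC(=O)/C(C)=C\C)[C@@H]2O[C@]2(C)CCC=O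
F2 | step 11 | (1R,4R,5S,6S,7R,8S)-4,5-epoxy-1-hydroxy-6-[(2Z)-2-methylbut-2-enoyloxy]germacra-10(14),11(13)-dien-8,12-olide (C1 epimer of 19) | C=C1C(=O)O[C@H]2CC(=C)[C@H](O)CC[C@@]3(C)O[C@H]3[C@@H](OC(=O)/C(C)=C\C)[C@H]12
F3 | step 9 | (4R,5S)-4-[(2R,3R)-3-ethenyl-3-methyloxirane-2-carbonyl]-5-(2-iodoprop-2-en-1-yl)-3-methylideneoxolan-2-one | C=C1C(=O)O[C@@H](CC(I)=C)[C@@H]1C(=O)[C@@H]2O[C@]2(C)C=C
F4 | step 10 | (S)-[(2S,3R)-3-ethenyl-3-methyloxiran-2-yl][(2S,3R)-2-(2-iodoprop-2-en-1-yl)-4-methylidene-5-oxooxolan-3-yl]methyl 2-[bis(2,2,2-trifluoroethoxy)phosphoryl]propanoate | C=C1C(=O)O[C@@H](CC(I)=C)[C@@H]1[C@H](OC(=O)C(C)P(=O)(OCC(F)(F)F)OCC(F)(F)F)[C@@H]2O[C@]2(C)C=C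
F5 | step 12 | (1S,4R,5S,6S,7R,8S)-1-(chloroacetoxy)-4,5-epoxy-6-[(2Z)-2-methylbut-2-enoyloxy]germacra-10(14),11(13)-dien-8,12-olide | C=C1C(=O)O[C@H]2CC(=C)[C@@H](OC(=O)CCl)CC[C@@]3(C)O[C@H]3[C@@H](OC(=O)/C(C)=C\C)[C@H]12
A1 | alternative 1 | (5S)-3-(bromomethyl)-5-{(3S)-5-[(2R,3R)-3-formyl-2-methyloxiran-2-yl]-2-methylidene-3-(triethylsilyloxy)pentyl}furan-2(5H)-one | BrCC1=C[C@H](CC(=C)[C@@H](O[Si](CC)(CC)CC)CC[C@@]2(C)O[C@H]2C=O)OC1=O
A2 | alternative 2 | (6S)-3-methyl-6-(prop-1-en-2-yl)cyclohex-2-en-1-one | O=C1C=C(C)CC[C@H]1C(C)=C
A3 | alternative 2 | (1S,6S)-1-(4,5-dihydrofuran-3-yl)-3-methyl-6-(prop-1-en-2-yl)cyclohex-2-en-1-ol | CC1=C[C@@](O)(C2=COCC2)[C@@H](CC1)C(C)=C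
A4 | alternative 3 | (1S,2Z,4R,5S,6S,7R,8S)-4,5-epoxy-1-hydroxy-6-[(2Z)-2-methylbut-2-enoyloxy]germacra-2,10(14),11(13)-trien-8,12-olide | C=C1C(=O)O[C@H]2CC(=C)[C@@H](O)/C=C\[C@@]3(C)O[C@H]3[C@@H](OC(=O)/C(C)=C\C)[C@H]12
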